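**Plan**

- Retrosynthetic cuts, in order: CO2H back to CO2Me; the (E)-C5'=C6' alkene of the side chain (Julia–Kocienski); the two ring bonds C4–C5 and O2–C3 of the 1,2-dioxolane together ([3+2] annulation of a peroxycarbenium ion with an alkene); the C9'=C10' styrene (cross-metathesis).
- Enabling feature: ring carbon C5 (CH3, side-chain CH2, O1) is a methyl ketone carbon that has kept an O–O bond, that is, a peroxycarbenium ion. C4H2–C3(CH3)(CH2CO2H) is the skeleton of methyl 3-methylbut-3-enoate, whose tertiary cation lies 1,3 to O2.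
- Forward: (R)-citronellic acid → methyl ketone → cleavage of the prenyl alkene to a C5' silyl ether → bis-silyl monoperoxyketal → dioxolane (the only ring) with its acetate arm in one step → aldehyde → diene chain → acid.
- Stereochemistry: C2' (R) comes from C3 of citronellic acid, whose C6=C7 bond marks the later C5'=C6' position. C5 (R) and C3 (S) come from a chiral-anion-controlled annulation. Both (E)-alkenes come from cross-metathesis and Julia–Kocienski olefination.
- The chain alkenes are kept out of the annulation, because a C5'=C6' alkene would attack the carbenium carbon through a six-membered transition state; hence the late olefination.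

Key step: step 5

Remark: the sense of induction of the chiral anion in step 5 cannot be predicted, so the catalyst antipode that leads to (3S,5R)-11 is assumed to be found by screening both enantiomers; compounds 1, 8, 13 and 14 are taken as commercial.

Step 1
Reactants: 1 (R)-citronellic acid [(3R)-3,7-dimethyloct-6-enoic acid]
Product: 3 (4R)-4,8-dimethylnon-7-en-2-one, via dilithium gem-diolate 2 (not isolated)
Conditions: MeLi (2.3 equiv), Et2O, 0 → 23 °C; inverse quench into cold 1 M HCl
Reagents that add atoms: methyllithium [Li]C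
Why: Two equivalents of MeLi convert the acid into the stable gem-diolate 2, which cannot take up a further methyl group and collapses to the methyl ketone only on acidic quench (ketone synthesis from a carboxylic acid and an organolithium), without touching the chiral-pool stereocentre.

Step 2
Reactants: 3 (4R)-4,8-dimethylnon-7-en-2-one
Product: 5 (4R)-7-hydroxy-4-methylheptan-2-one, via keto aldehyde 4 (not isolated)
Conditions: O3, CH2Cl2, −78 °C; PPh3 (1.2 equiv), −78 → 0 °C; then NaBH(OAc)3 (1.5 equiv), AcOH, 0 → 23 °C
Reagents that add atoms: ozone [O-][O+]=O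
Why: Ozonolysis cleaves the only C=C bond, PPh3 reduces the ozonide to keto aldehyde 4, and NaBH(OAc)3 reduces the aldehyde but not the methyl ketone (chemoselective triacetoxyborohydride reduction), so the aldol-prone 1,6-keto aldehyde is never isolated.

Step 3
Reactants: 5 (4R)-7-hydroxy-4-methylheptan-2-one
Product: 6 triethyl{[(4R)-4-methyl-7-(triethylsilyloxy)hept-1-en-2-yl]oxy}silane
Conditions: LiN(iPr)2 (2.3 equiv), THF, −78 °C; Et3SiCl (2.6 equiv), −78 → 23 °C
Reagents that add atoms: chlorotriethylsilane CC[Si](Cl)(CC)CC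
Why: LiN(iPr)2 removes the hydroxyl proton and, under kinetic control, a methyl proton, and Et3SiCl traps both oxygens (kinetic silyl enol ether formation with O-silylation); any internal enol ether isomer would give the same product in step 4.

Step 4
Reactants: 6 triethyl{[(4R)-4-methyl-7-(triethylsilyloxy)hept-1-en-2-yl]oxy}silane
Product: 7 (4R)-4-methyl-2,7-bis(triethylsilyloxy)-2-(triethylsilylperoxy)heptane (both C2 epimers)
Conditions: Co(thd)2 [Co(C11H19O2)2, divalent cobalt, thd = 2,2,6,6-tetramethylheptane-3,5-dionate] (10 mol %), O2 (1 atm), Et3SiH (2 equiv), 1,2-dichloroethane, 23 °C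
Reagents that add atoms: dioxygen O=O; triethylsilane CC[SiH](CC)CC
Why: In this Isayama–Mukaiyama silylperoxidation, a reaction type known for silyl enol ethers, a cobalt hydride transfers a hydrogen atom to the enol ether CH2 and the α-silyloxy tertiary radical captures O2 and is silylated; the new ketal carbon forms as both epimers, which does not matter because it becomes planar in step 5.

Step 5
Reactants: 7 (4R)-4-methyl-2,7-bis(triethylsilyloxy)-2-(triethylsilylperoxy)heptane; 8 methyl 3-methylbut-3-enoate
Product: 11 methyl 2-[(3S,5R)-3,5-dimethyl-5-[(2R)-2-methyl-5-(triethylsilyloxy)pentyl]-1,2-dioxolan-3-yl]acetate, via peroxycarbenium ion 9 (not isolated), via tertiary carbenium ion 10 (not isolated)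
Conditions: chiral confined imidodiphosphorimidate Brønsted acid (IDPi type, BINOL backbone, N-triflyl groups; 5 mol %), 8 (3 equiv), toluene, −78 → −40 °C; Et3N quench
Reagents that add atoms: none
Why: Proposed new method: the silylated form of the chiral acid (Et3Si–X*, formed from the acid and 7) abstracts the triethylsilyloxy group of 7 to give peroxycarbenium ion 9 as a contact ion pair with the confined anion X*−, the CH2 terminus of 8 adds to the carbenium carbon (C5 of the ring) to give tertiary cation 10, the silylated distal peroxide oxygen captures this cation, and Et3Si+ returns to X*− so that (Et3Si)2O is the only by-product. The closest known reaction types are the SnCl4-mediated [3+2] annulation of silyl peroxyketals with 1,1-disubstituted alkenes (same two bonds, no chiral control) and confined chiral acid-catalysed asymmetric Prins reactions of oxocarbenium ion pairs with simple alkenes. The dioxolane closes by a stepwise polar [3+2] process (the C–O–O unit plus the two alkene carbons), the last bond arising from oxygen capture of the free tertiary carbenium centre in a five-membered closure. C5 (R) is set by the face of the planar peroxycarbenium ion that the anion leaves open, the methyl versus CH2R distinction being of the kind such anions are known to make in small ketones; C3 (S) is set in the ring closure, where the anion pocket and the preference to hold the CH2CO2Me arm trans to the long chain decide which face of the cation meets oxygen. The step needs catalyst control over the weak 1,3-induction of the remote C2' methyl group, O–C capture faster than proton loss from 10 (favoured by the silylperoxy oxygen held five atoms away at low temperature), and no competing π-nucleophile, which is why no chain alkene is present.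

Step 6
Reactants: 11 methyl 2-[(3S,5R)-3,5-dimethyl-5-[(2R)-2-methyl-5-(triethylsilyloxy)pentyl]-1,2-dioxolan-3-yl]acetate
Product: 12 methyl 2-[(3S,5R)-3,5-dimethyl-5-[(2R)-2-methyl-5-oxopentyl]-1,2-dioxolan-3-yl]acetate
Conditions: (COCl)2 (3 equiv), DMSO (6 equiv), CH2Cl2, −78 → −40 °C; Et3N (10 equiv), −78 → 0 °C
Reagents that add atoms: none
Why: Under Swern conditions a primary triethylsilyl ether is cleaved by the chlorosulfonium salt and oxidised directly to the aldehyde (oxidative desilylation), while the hindered di-tertiary peroxide and the ester do not react with activated DMSO or Et3N at low temperature.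

Step 7
Reactants: 13 pent-4-en-1-ol; 14 styrene
Product: 15 (4E)-5-phenylpent-4-en-1-ol
Conditions: second-generation Grubbs catalyst RuCl2(=CHPh)(PCy3)(H2IMes) (2 mol %), 14 (3 equiv), CH2Cl2, 40 °C
Reagents that add atoms: none
Why: Olefin cross-metathesis of a terminal alkene with excess styrene favours the cross product and gives the conjugated (E)-alkene under thermodynamic control, which sets the C9'=C10' geometry.

Step 8
Reactants: 15 (4E)-5-phenylpent-4-en-1-ol
Product: 16 1-phenyl-5-{[(4E)-5-phenylpent-4-en-1-yl]sulfanyl}-1H-tetrazole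
Conditions: 1-phenyl-1H-tetrazole-5-thiol, PPh3, DIAD, THF, 0 → 23 °C
Reagents that add atoms: 1-phenyl-1H-tetrazole-5-thiol Sc1nnnn1-c1ccccc1
Why: Mitsunobu thioetherification of an unhindered primary alcohol with the acidic heteroaryl thiol proceeds by SN2 displacement of the oxyphosphonium ion.

Step 9
Reactants: 16 1-phenyl-5-{[(4E)-5-phenylpent-4-en-1-yl]sulfanyl}-1H-tetrazole
Product: 17 1-phenyl-5-{[(4E)-5-phenylpent-4-en-1-yl]sulfonyl}-1H-tetrazole
Conditions: (NH4)6Mo7O24·4H2O (10 mol %), 30% aq H2O2 (5 equiv), EtOH, 0 → 23 °C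
Reagents that add atoms: hydrogen peroxide OO
Why: Molybdate-catalysed H2O2 oxidation takes the sulfide to the sulfone much faster than it epoxidises the styrenyl alkene (chemoselective sulfide oxidation).

Step 10
Reactants: 12 methyl 2-[(3S,5R)-3,5-dimethyl-5-[(2R)-2-methyl-5-oxopentyl]-1,2-dioxolan-3-yl]acetate; 17 1-phenyl-5-{[(4E)-5-phenylpent-4-en-1-yl]sulfonyl}-1H-tetrazole
Product: 18 methyl 2-[(3S,5R)-3,5-dimethyl-5-[(2R,5E,9E)-2-methyl-10-phenyldeca-5,9-dien-1-yl]-1,2-dioxolan-3-yl]acetate
Conditions: 17 (1.3 equiv), KN(SiMe3)2 (1.25 equiv), DME, −60 °C; then 12, −60 → 23 °C; aq NH4Cl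
Reagents that add atoms: none
Why: In this Julia–Kocienski olefination the pre-formed potassium sulfonyl carbanion adds to the unbranched aldehyde, Smiles rearrangement and loss of SO2 and the tetrazolone follow, and with KN(SiMe3)2 in DME the open anti-selective addition should favour the (E)-C5'=C6' alkene, the carbanion being consumed by the aldehyde faster than it can enolise the ester or attack the hindered O–O bond.

Step 11
Reactants: 18 methyl 2-[(3S,5R)-3,5-dimethyl-5-[(2R,5E,9E)-2-methyl-10-phenyldeca-5,9-dien-1-yl]-1,2-dioxolan-3-yl]acetate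
Product: 19 2-[(3S,5R)-3,5-dimethyl-5-[(2R,5E,9E)-2-methyl-10-phenyldeca-5,9-dien-1-yl]-1,2-dioxolan-3-yl]acetic acid
Conditions: LiOH·H2O (3 equiv), THF/H2O (3:1), 0 → 23 °C; then 1 M HCl to pH 3
Reagents that add atoms: lithium hydroxide [Li+].[OH-]
Why: Saponification of the unhindered methyl ester is precedented for 1,2-dioxolane-3-acetates, the fully substituted peroxide carbons carry no α-hydrogen for a Kornblum–DeLaMare fragmentation, and the carboxylate once formed resists further enolisation.

**Compound list**

1 | (R)-citronellic acid, (3R)-3,7-dimethyloct-6-enoic acid | C[C@H](CCC=C(C)C)CC(=O)O | starting material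
2 | dilithium (4R)-4,8-dimethylnon-7-ene-2,2-diolate | C[C@H](CCC=C(C)C)CC(C)([O-])[O-].[Li+].[Li+] | intermediate
3 | (4R)-4,8-dimethylnon-7-en-2-one | C[C@H](CCC=C(C)C)CC(C)=O | intermediate
4 | (4R)-4-methyl-6-oxoheptanal | C[C@H](CCC=O)CC(C)=O | intermediate
5 | (4R)-7-hydroxy-4-methylheptan-2-one | C[C@H](CCCO)CC(C)=O | intermediate
6 | triethyl{[(4R)-4-methyl-7-(triethylsilyloxy)hept-1-en-2-yl]oxy}silane | C[C@H](CCCO[Si](CC)(CC)CC)CC(=C)O[Si](CC)(CC)CC | intermediate
7 | (4R)-4-methyl-2,7-bis(triethylsilyloxy)-2-(triethylsilylperoxy)heptane, both C2 epimers | C[C@H](CCCO[Si](CC)(CC)CC)CC(C)(O[Si](CC)(CC)CC)OO[Si](CC)(CC)CC | intermediate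
8 | methyl 3-methylbut-3-enoate | C=C(C)CC(=O)OC | starting material
9 | peroxycarbenium ion, (4R)-4-methyl-7-(triethylsilyloxy)heptan-2-ylidene(triethylsilyloxy)oxonium | C[C@H](CCCO[Si](CC)(CC)CC)CC(C)=[O+]O[Si](CC)(CC)CC | intermediate
10 | tertiary carbenium ion after C–C bond formation, peroxide carbon already in the product configuration | C[C@H](CCCO[Si](CC)(CC)CC)C[C@](C)(C[C+](C)CC(=O)OC)OO[Si](CC)(CC)CC | intermediate
11 | methyl 2-[(3S,5R)-3,5-dimethyl-5-[(2R)-2-methyl-5-(triethylsilyloxy)pentyl]-1,2-dioxolan-3-yl]acetate | C[C@H](CCCO[Si](CC)(CC)CC)C[C@]1(C)C[C@@](C)(CC(=O)OC)OO1 | intermediate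
12 | methyl 2-[(3S,5R)-3,5-dimethyl-5-[(2R)-2-methyl-5-oxopentyl]-1,2-dioxolan-3-yl]acetate | C[C@H](CCC=O)C[C@]1(C)C[C@@](C)(CC(=O)OC)OO1 | intermediate
13 | pent-4-en-1-ol | C=CCCCO | starting material
14 | styrene | C=Cc1ccccc1 | starting material
15 | (4E)-5-phenylpent-4-en-1-ol | OCCC/C=C/c1ccccc1 | intermediate
16 | 1-phenyl-5-{[(4E)-5-phenylpent-4-en-1-yl]sulfanyl}-1H-tetrazole | c1ccccc1/C=C/CCCSc1nnnn1-c1ccccc1 | intermediate
17 | 1-phenyl-5-{[(4E)-5-phenylpent-4-en-1-yl]sulfonyl}-1H-tetrazole | c1ccccc1/C=C/CCCS(=O)(=O)c1nnnn1-c1ccccc1 | intermediate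
18 | methyl 2-[(3S,5R)-3,5-dimethyl-5-[(2R,5E,9E)-2-methyl-10-phenyldeca-5,9-dien-1-yl]-1,2-dioxolan-3-yl]acetate | C[C@H](CC/C=C/CC/C=C/c1ccccc1)C[C@]1(C)C[C@@](C)(CC(=O)OC)OO1 | intermediate
19 | 2-[(3S,5R)-3,5-dimethyl-5-[(2R,5E,9E)-2-methyl-10-phenyldeca-5,9-dien-1-yl]-1,2-dioxolan-3-yl]acetic acid | C[C@H](CC/C=C/CC/C=C/c1ccccc1)C[C@]1(C)C[C@@](C)(CC(=O)O)OO1 | target

**Step count**

Total steps: 11. Longest linear sequence: 8 steps (steps 1 to 6, then 10 and 11); steps 7 to 9 make the sulfone side branch.

**Steps most likely to fail**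

1. Step 5. What may go wrong: the silyl-transfer cycle may not turn over, the chiral anion may distinguish the two faces of the peroxycarbenium ion and the two closure modes too weakly, or the tertiary cation may lose a proton before oxygen capture. Fallback (known chemistry, stereocontrol exchanged for separation): set out from 7 and 8 with stoichiometric SnCl4 in CH2Cl2 at −78 °C, the established achiral Lewis acid annulation of silyl peroxyketals with 1,1-disubstituted alkenes. This should give the stereoisomer mixture methyl 2-[3,5-dimethyl-5-[(2R)-2-methyl-5-(triethylsilyloxy)pentyl]-1,2-dioxolan-3-yl]acetate F1 (all C3/C5 isomers). The pair with the two long arms trans is separated on silica, and the (3S,5R) isomer is then isolated by preparative HPLC on a chiral stationary phase, which returns to the route at 11.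

2. Step 10. What may go wrong: erosion of (E) selectivity in the addition step, and enolisation or self-condensation of the ester-bearing aldehyde under the basic carbanion. Fallback (roles of the two fragments exchanged, so that the valuable fragment is the nucleophile and a simple aldehyde is used in excess): set out from 11 and 15. PPTS in MeOH should release the alcohol methyl 2-[(3S,5R)-5-[(2R)-5-hydroxy-2-methylpentyl]-3,5-dimethyl-1,2-dioxolan-3-yl]acetate F2. Mitsunobu reaction with 1-phenyl-1H-tetrazole-5-thiol (PPh3, DIAD) gives the sulfide methyl 2-[(3S,5R)-3,5-dimethyl-5-[(2R)-2-methyl-5-[(1-phenyl-1H-tetrazol-5-yl)sulfanyl]pentyl]-1,2-dioxolan-3-yl]acetate F3. Molybdate-catalysed H2O2 oxidation then gives the sulfone methyl 2-[(3S,5R)-3,5-dimethyl-5-[(2R)-2-methyl-5-[(1-phenyl-1H-tetrazol-5-yl)sulfonyl]pentyl]-1,2-dioxolan-3-yl]acetate F4. In parallel, 15 is oxidised with Dess–Martin periodinane to (4E)-5-phenylpent-4-enal F5. KN(SiMe3)2 is added at −78 °C to F4 in the presence of excess F5 in DME, so that the carbanion is trapped as it forms, and the route is rejoined at 18.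

3. Step 4. What may go wrong: over-reduction of the peroxyl intermediate back to the ketone level, and hydrolytic loss of the bis-silyl peroxyketal on handling. Fallback (the peroxyketal is made by ozonolysis in methanol instead of radical peroxidation): set out from 5. Et3SiCl and imidazole give (4R)-4-methyl-7-(triethylsilyloxy)heptan-2-one F6. Wittig methylenation (Ph3PCH3Br, KOtBu, THF) gives triethyl{[(4R)-4,6-dimethylhept-6-en-1-yl]oxy}silane F7. Ozonolysis in MeOH/CH2Cl2 at −78 °C, in which methanol traps the more substituted carbonyl oxide, gives (4R)-2-methoxy-4-methyl-7-(triethylsilyloxy)heptan-2-yl hydroperoxide F8. Silylation (Et3SiCl, imidazole) gives triethyl{[(4R)-2-methoxy-4-methyl-7-(triethylsilyloxy)heptan-2-yl]peroxy}silane F9. F9 takes the place of 7 under the conditions of step 5, with methoxide as the leaving group, and the route is rejoined at 11.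

**Further compounds**

F1 | step 5 | methyl 2-[3,5-dimethyl-5-[(2R)-2-methyl-5-(triethylsilyloxy)pentyl]-1,2-dioxolan-3-yl]acetate, mixture of C3/C5 stereoisomers | C[C@H](CCCO[Si](CC)(CC)CC)CC1(C)CC(C)(CC(=O)OC)OO1
F2 | step 10 | methyl 2-[(3S,5R)-5-[(2R)-5-hydroxy-2-methylpentyl]-3,5-dimethyl-1,2-dioxolan-3-yl]acetate | C[C@H](CCCO)C[C@]1(C)C[C@@](C)(CC(=O)OC)OO1
F3 | step 10 | methyl 2-[(3S,5R)-3,5-dimethyl-5-[(2R)-2-methyl-5-[(1-phenyl-1H-tetrazol-5-yl)sulfanyl]pentyl]-1,2-dioxolan-3-yl]acetate | C[C@H](CCCSc1nnnn1-c1ccccc1)C[C@]1(C)C[C@@](C)(CC(=O)OC)OO1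
F4 | step 10 | methyl 2-[(3S,5R)-3,5-dimethyl-5-[(2R)-2-methyl-5-[(1-phenyl-1H-tetrazol-5-yl)sulfonyl]pentyl]-1,2-dioxolan-3-yl]acetate | C[C@H](CCCS(=O)(=O)c1nnnn1-c1ccccc1)C[C@]1(C)C[C@@](C)(CC(=O)OC)OO1
F5 | step 10 | (4E)-5-phenylpent-4-enal | O=CCC/C=C/c1ccccc1
F6 | step 4 | (4R)-4-methyl-7-(triethylsilyloxy)heptan-2-one | C[C@H](CCCO[Si](CC)(CC)CC)CC(C)=O
F7 | step 4 | triethyl{[(4R)-4,6-dimethylhept-6-en-1-yl]oxy}silane | C[C@H](CCCO[Si](CC)(CC)CC)CC(C)=C
F8 | step 4 | (4R)-2-methoxy-4-methyl-7-(triethylsilyloxy)heptan-2-yl hydroperoxide, both C2 epimers | C[C@H](CCCO[Si](CC)(CC)CC)CC(C)(OC)OO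
F9 | step 4 | triethyl{[(4R)-2-methoxy-4-methyl-7-(triethylsilyloxy)heptan-2-yl]peroxy}silane, both C2 epimers | C[C@H](CCCO[Si](CC)(CC)CC)CC(C)(OC)OO[Si](CC)(CC)CC
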